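The readings stem from a simulated flask on assumed constants; noise was put on by code.

The ratio we follow in the grey flask is the split: how fast free monomer turns into dormant form, over how fast living ends take it into chains, each as a pseudo-first-order rate constant.

common to all: initiator 2.5 mol%

| charge | free monomer | temperature | remark | time |
|---|---|---|---|---|
| grey | 0.10 M | −20 °C | the very flask that is asked about, followed so far |  |
| teal | 0.20 M | −25 °C | run made earlier |  |
| flask | 0.10 M | −20 °C |  | 3.0 d |

| run | time / h | monomer in chains / % | free monomer / % |
|---|---|---|---|
| grey | 8.00 | 14.6 | 54.7 |
| grey | 15.0 | 28.7 | 28.6 |
| grey | 20.0 | 34.4 | 15.6 |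
| grey | 30.0 | 42.6 | 6.0 |
| grey | 40.0 | 46.1 | 1.8 |
| teal | 0.500 | 0.8 | 98.9 |
| teal | 1.00 | 0 | 98.4 |
| teal | 1.33 | 1.3 | 96.5 |
| teal | 2.00 | 2.9 | 93.8 |
| teal | 2.50 | 2.3 | 92.7 |
| teal | 3.00 | 3.7 | 88.4 |

(each reading ± 1 percentage point)

- oak: at 3.0 d raise the temperature by 15 K, then wait 6.0 d
- birch: change nothing and wait 6.0 d more
- larch: at 3.0 d take out 90% of the monomer in chains then present, then wait 6.0 d
- maple: at 3.0 d add initiator, 100% of the amount charged, then wait 6.0 d

- monomer in chains that was removed still counts
- candidate steps: free monomer + initiator -> living end + monomer in chains; free monomer + living end -> monomer in chains + living end; free monomer <-> dormant form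
- additions bring no volume worth counting

- monomer in chains, in percent of the free monomer first charged, at 3.0 d
- the option that brings most further monomer in chains ("none" if no option brings more than 2 percentage points) (oak / birch / larch / maple / none)
- monomer in chains present, with what was taken out counted in, in percent of the free monomer first charged, after larch
- monomer in chains present, with what was taken out counted in, in percent of the free monomer first charged, after maple

Where does free monomer go? Whatever is neither free nor in chains is dormant, so the grey run up to 8.00 h reads dormant formation at 0.0496 h⁻¹, and between 30.0 h and 40.0 h it reads capture at 0.0897 h⁻¹. The early reading over this late one makes the split 0.553, so for that late stage we reckon a share 64.4% of free monomer reaching chains.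

How much is still to come? At 40.0 h the grey flask reads 52.1% as dormant form and 1.8% free, and by our share that free monomer reckons to lift chains to 47.3%. We therefore expect a little above this at 3.0 d, and any larger gain has to be released from dormant form.

Which option speeds that release? Initiator becomes living end by meeting free monomer, so even doubled initiator at this free monomer starts living ends at hardly any of the rate at charge, and we hold maple level with birch. Monomer in chains is a reactant in none of the candidate steps, so, taking the living ends to stay in the flask, we hold larch level with birch too. The teal run reads dormant formation at 0.0280 h⁻¹; free monomer is the lone reactant of that candidate step, so we take this constant to be free of the teal charge of 0.20 M, and since 15 K is 3 times the gap between −25 °C and −20 °C, these scattered readings give the forward step a rough factor near 5.59. If release rises alike, oak is our choice.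

The forecast gives 50.5%, oak, 57% after larch and 67% after maple, on its ground that “The dormant pool then feeds chains slowly”; it parts from us in ranking larch and maple apart.

The flask gives 49.7% at 3.0 d, and oak brings 49 percentage points further, against 13 points for birch, 13 points for larch and 13 points for maple, with totals of 62.3% after larch and 62.7% after maple.

    free monomer + initiator → living end + monomer in chains (k = 0.420 M⁻¹ h⁻¹, Ea = 64.0 kJ mol⁻¹)
    free monomer + living end → monomer in chains + living end, rate k2*[living end]*[free monomer] (k = 74.0 M⁻¹ h⁻¹, Ea = 44.0 kJ mol⁻¹)
    free monomer ⇌ dormant form (K = 15.0, k = 0.0490 h⁻¹, Ea = 76.0 kJ mol⁻¹, ΔH = −34.0 kJ mol⁻¹)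
    (constants at −20 °C)

At 72.0 h the flask's free monomer has a half-life of 9.4 h into chains and 14 h into dormant form by the forward step alone, so the split there, forward step over chains, stands at 0.66. Carried to the neighbour charged with 4.2 mol% of initiator, our split of 0.553 is scaled by living ends of 0.00145 M against 9.99 × 10⁻⁴ M to 0.382, and a balance of release from 40.2% dormant form against both exits reckons free monomer there at 0.859%, where that neighbour holds 0.853%.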